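(Its constants are invented; no experiment stands behind them.)

This flask is read through a ratio of two amounts: electrophile open to coupling over nucleophile able to couple.

    electrophile + nucleophile → acid set free + target (k1 = 0.0318 M⁻¹ min⁻¹)
    nucleophile + acid set free ⇌ protonated nucleophile, settled at all times (K2 = 145 M⁻¹)
    acid set free + free base ⇌ salt of the base, settled at all times (K3 = 178 M⁻¹)
    nucleophile + target ⇌ idle adduct, settled at all times (K4 = 13 M⁻¹)
    electrophile + protic impurity → quenched substrate (k5 = 0.364 M⁻¹ min⁻¹)

electrophile 0.50 M; nucleophile 0.550 M; free base 1.50 M; protic impurity 0.0250 M; time 2.5 h

* part of the electrophile that has reacted at 2.5 h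
* share of free nucleophile in free nucleophile and protonated nucleophile together, at 2.5 h

- for target the idle adduct is counted in
- run time (flask): 2.5 h

**Electrophile open.** Protic impurity has a half-life of 3.81 min against the charged electrophile, shorter than the 0.66 h of electrophile by coupling. Its whole charge therefore counts as lost electrophile, leaving E = 0.475 M.

**Nucleophile capacity.** The adduct constant times the nucleophile charge is 7.2, so each target is taken to hold a second nucleophile. The nucleophile charge then serves N = 0.275 M, half of it, the capacity: the target that can form with a second nucleophile bound to each. E/N is 1.73. Electrophile remains the limiting reagent, 0.50 M charged against 0.550 M of nucleophile. Adduct binding is reversible, so N is no ceiling on target; it is the amount at which free nucleophile runs out in this reckoning.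

**Reckoning.** With x coupled, the rate is twice 0.0318 M⁻¹ min⁻¹ times (E − x)(N − x). Integration over 2.5 h gives x = 0.256 M, so c is 56.2%, on the low side since binding is taken as complete. Free base binds acid more strongly than nucleophile does, 270 against 80; with salt equal to x, fr is 85.6%.

**Forecast.** The forecast gives 62.5% and 85%, reasoning that “the target ties up most of the free nucleophile as idle adduct”.

**Result.** The flask gives 62.4% and 84.8%, with the reckoned c lying 6.2 percentage points below. At 2.50 h its target stands at 57.4% of the electrophile charged, about half of it as idle adduct. In the neighbour flask with 0.30 M of electrophile, N is unchanged and E/N is 1.00. The equal-amounts form of the same rate gives x = 0.199 M, hence c = 74.7%. That neighbour flask gives 76.5%, with 23.5% of its electrophile left.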